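**Plan**
Cuts: C4a–C4 and O1–C2 of ring C. This gives ring A as a phenol and ethyl 4-methoxybenzoylacetate (C2–C3–C4 plus ring B).
Enabling feature: C5–OH and O1 (on C8a) both flank C4a, and the C6 and C8 methoxy groups mirror each other across the C4a–C7 axis. Ring A is therefore the symmetric 4,5,6-trimethoxyresorcinol, with C4a as its only ring C–H.
Forward: 1,2,3-trimethoxybenzene is dibrominated at C4/C6, then each C–Br becomes C–B and then C–OH.
Rings A and B are bought. Ring C is the only ring made and closes last, in one acid-free thermal condensation that leaves the 5-OH free.
Stereochemistry: none. The target has no stereocentre and no stereogenic double bond.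

Key step: step 4

Assumption: 1,2,3-trimethoxybenzene and ethyl 3-(4-methoxyphenyl)-3-oxopropanoate are taken as catalogue chemicals.

**Step 1**
Reactants: 1 1,2,3-trimethoxybenzene
Product: 2 1,5-dibromo-2,3,4-trimethoxybenzene (one Br next to each outer methoxy group; the single remaining ring H lies between the two Br)
Conditions: NBS (2.1 equiv), MeCN, 0 °C → rt
Reagents that add atoms: N-bromosuccinimide, O=C1CCC(=O)N1Br
Why: Electrophilic aromatic bromination should place both bromines at C4/C6 of 1, because each of these carbons is ortho to one outer methoxy group and para to the other, whereas C5 is para only to the twisted, weakly donating central methoxy group and so stays as the C–H that becomes C4a.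

**Step 2**
Reactants: 2 1,5-dibromo-2,3,4-trimethoxybenzene
Product: 3 2,2'-(4,5,6-trimethoxy-1,3-phenylene)bis(4,4,5,5-tetramethyl-1,3,2-dioxaborolane)
Conditions: B2pin2 (2.6 equiv), PdCl2(dppf) (5 mol %), KOAc (6 equiv), 1,4-dioxane, 90 °C, Ar
Reagents that add atoms: bis(pinacolato)diboron, CC1(C)OB(OC1(C)C)B1OC(C)(C)C(C)(C)O1
Why: This is a twofold Miyaura borylation (oxidative addition of zerovalent palladium into each C–Br bond, acetate-assisted transmetalation with the diboron reagent, reductive elimination), routine for aryl bromides with one ortho alkoxy group, in which the weak base KOAc holds back Suzuki-type self-coupling and the methyl ethers are inert.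

**Step 3**
Reactants: 3 2,2'-(4,5,6-trimethoxy-1,3-phenylene)bis(4,4,5,5-tetramethyl-1,3,2-dioxaborolane)
Product: 4 4,5,6-trimethoxybenzene-1,3-diol (4,5,6-trimethoxyresorcinol)
Conditions: 30% aq H2O2 (3 equiv), THF, 0 °C → rt, Ar
Reagents that add atoms: hydrogen peroxide, OO
Why: In this peroxide ipso-hydroxylation of an arylboronate, hydroperoxide adds to boron, the aryl group migrates from boron to oxygen at the carbon that carried boron, and hydrolysis of the borate frees each phenol, while the base-free medium and argon should keep the electron-rich resorcinol from further oxidation.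

**Step 4**
Reactants: 4 4,5,6-trimethoxybenzene-1,3-diol; 5 ethyl 3-(4-methoxyphenyl)-3-oxopropanoate
Product: 9 5-hydroxy-6,7,8-trimethoxy-2-(4-methoxyphenyl)-4H-chromen-4-one (the target), via 4-methoxybenzoylketene 6 (not isolated), via 2,6-dihydroxyaryl 1,3-diketone 7 (not isolated), via cyclic hemiketal 8 (not isolated)
Conditions: neat melt, 5 (2 equiv, added in portions), Ar, 240–250 °C, EtOH and H2O distilled off
Reagents that add atoms: none
Why: Above roughly 200 °C the enol form of 5 expels ethanol to give aroylketene 6, whose ketene carbon is attacked by C2 of 4, the only ring C–H and one pushed by two ortho hydroxyls and a para methoxy group, so that the C4a–C4 bond forms and 1,3-diketone 7 results, while O-acylation is reversible at this temperature and drains back into the C-acylation channel. One of the two equivalent phenol oxygens of 7 then adds to the aryl ketone carbonyl in a 6-exo-trig closure (O1–C2 bond, ring C) to hemiketal 8, and loss of water gives the conjugated pyranone of 9. The closest known reaction type is the Mentzer thermal pyrone synthesis, the acid-free relative of the Simonis chromone cyclisation, which is established for phloroglucinol-type phenols and ethyl aroylacetates as a way to 5-hydroxyflavones. No stereocentre is created in 9, since the hemiketal carbon of 8 forms as a racemate and becomes sp2 on dehydration. The selectivity needed is flavone over the 4-arylcoumarin of a Pechmann reaction, and it is secured by leaving out any acid, so that the ring carbon meets the ester-derived ketene carbon and not an activated ketone; regiochemistry needs no control because 4 offers one free carbon and its mirror plane through C2 and C5 makes both closures the same. The hydroxyl that stays out of the ring ends as the C5–OH hydrogen-bonded to the C4 carbonyl, which also shields it from further acylation.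

**Compound list**
1 | 1,2,3-trimethoxybenzene | COc1cccc(OC)c1OC | starting material
2 | 1,5-dibromo-2,3,4-trimethoxybenzene | COc1c(Br)cc(Br)c(OC)c1OC | intermediate
3 | 2,2'-(4,5,6-trimethoxy-1,3-phenylene)bis(4,4,5,5-tetramethyl-1,3,2-dioxaborolane) | COc1c(B2OC(C)(C)C(C)(C)O2)cc(B2OC(C)(C)C(C)(C)O2)c(OC)c1OC | intermediate
4 | 4,5,6-trimethoxybenzene-1,3-diol | COc1c(O)cc(O)c(OC)c1OC | intermediate
5 | ethyl 3-(4-methoxyphenyl)-3-oxopropanoate | CCOC(=O)CC(=O)c1ccc(OC)cc1 | starting material
6 | 4-methoxybenzoylketene, 3-(4-methoxyphenyl)-3-oxoprop-1-en-1-one | COc1ccc(cc1)C(=O)C=C=O | intermediate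
7 | 1-(2,6-dihydroxy-3,4,5-trimethoxyphenyl)-3-(4-methoxyphenyl)propane-1,3-dione | COc1ccc(cc1)C(=O)CC(=O)c1c(O)c(OC)c(OC)c(OC)c1O | intermediate
8 | 2,5-dihydroxy-6,7,8-trimethoxy-2-(4-methoxyphenyl)chroman-4-one (racemic hemiketal) | COc1ccc(cc1)C1(O)CC(=O)c2c(O)c(OC)c(OC)c(OC)c2O1 | intermediate
9 | 5-hydroxy-6,7,8-trimethoxy-2-(4-methoxyphenyl)-4H-chromen-4-one | COc1ccc(-c2cc(=O)c3c(O)c(OC)c(OC)c(OC)c3o2)cc1 | target

**Totals**
Total step count: 4. Longest linear sequence: 4 steps (1 → 2 → 3 → 4 → 9).

**Steps most likely to fail**

Step 4 carries the most risk.
- Risk: at the temperature needed, self-addition of the ketene may outrun acylation of the ring. The water released may also break down the ketoester by decarboxylation, and the electron-rich phenol may slowly darken.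
- Fallback: it sets out from 4 and builds the same diketone stepwise at low temperature.
  - Friedel–Crafts C-acetylation at the lone ring carbon (AcOH, BF3·OEt2, 80 °C) should give 1-(2,6-dihydroxy-3,4,5-trimethoxyphenyl)ethan-1-one F1.
  - Full deprotonation with LiN(SiMe3)2 (5 equiv, THF, −78 °C) is followed by C-acylation of the ketone enolate with 4-methoxybenzoyl chloride. This is the polyanion form of the Baker–Venkataraman route.
  - The fallback comes back to the route at 7, now isolated. Catalytic H2SO4 in AcOH at 95 °C then cyclodehydrates 7 to 9.
  - The symmetry of ring A again makes either closure equivalent.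

Step 2 comes next.
- Risk: oxidative addition into this electron-rich dibromide is slow. Hydrodebromination, stalling after the first borylation and cross-coupling between borylated and unreacted sites may all take material away.
- Fallback: it sets out from 2 and replaces palladium catalysis by halogen–metal exchange with in situ trapping.
  - n-BuLi (2.2 equiv) is added to 2 and B(OiPr)3 in THF/toluene at −78 °C. Each aryllithium is captured before the second exchange, so no dilithio species is needed.
  - Work-up with aqueous HCl should give (4,5,6-trimethoxy-1,3-phenylene)diboronic acid F2.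
  - Oxidation of F2 with aqueous H2O2 in THF, as in step 3, brings the fallback back to the route at 4.

Step 3 is third.
- Risk: the ring may be over-oxidised by peroxide or by air during work-up. Polar product may also be lost to the aqueous phase or during separation from the diol by-product.
- Fallback: it sets out from 2 and avoids any oxidant.
  - Palladium-catalysed C–O coupling with benzyl alcohol ([Pd(allyl)Cl]2, RockPhos, Cs2CO3, toluene, 90 °C) should give the storable 1,5-bis(benzyloxy)-2,3,4-trimethoxybenzene F3.
  - Hydrogenolysis (H2, Pd/C, EtOAc, rt) frees both phenols under neutral, reducing conditions and comes back to the route at 4.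
  - After filtration and evaporation, 4 can go straight into step 4.

**Further compounds**
F1 | step 4 | 1-(2,6-dihydroxy-3,4,5-trimethoxyphenyl)ethan-1-one | CC(=O)c1c(O)c(OC)c(OC)c(OC)c1O
F2 | step 2 | (4,5,6-trimethoxy-1,3-phenylene)diboronic acid | COc1c(B(O)O)cc(B(O)O)c(OC)c1OC
F3 | step 3 | 1,5-bis(benzyloxy)-2,3,4-trimethoxybenzene | COc1c(OCc2ccccc2)cc(OCc2ccccc2)c(OC)c1OC
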